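I took a small charge of second catalyst to be what turns the intermediate into product, so I asked how fast that exit runs in green and how much slowing it meets by the asked time.

common to all: free catalyst 17 mol%

| charge | substrate | reagent | second catalyst | temperature | remark | time |
|---|---|---|---|---|---|---|
| autumn | 66 mM | 1.5 equiv | 1 mol% | 80 °C | run made earlier |  |
| winter | 120 mM | 1.5 equiv | 1 mol% | 92 °C | run made earlier |  |
| dawn | 47 mM | 2.4 equiv | 1 mol% | 80 °C | run made earlier |  |
| violet | 47 mM | 1.50 equiv | 0.3 mol% | 100 °C |  | 25 h |
| green | 100 mM | 4.50 equiv | 1 mol% | 100 °C |  | 25 h |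
| ochre | 47 mM | 1.50 equiv | 1 mol% | 100 °C |  | 25 h |
| grey | 47 mM | 3.00 equiv | 0.3 mol% | 100 °C |  | 25 h |
| red | 47 mM | 6.00 equiv | 4 mol% | 85 °C |  | 25 h |

| run | time / h | product / % | substrate / % |
|---|---|---|---|
| autumn | 10.0 | 2.9 | 55.1 |
| autumn | 20.0 | 9.5 | 40.0 |
| autumn | 30.0 | 15.6 | 33.9 |
| autumn | 60.0 | 31.3 | 25.9 |
| winter | 4.00 | 8.4 | 50.2 |
| winter | 8.00 | 19.5 | 39.8 |
| winter | 12.0 | 28.8 | 35.1 |
| winter | 20.0 | 43.9 | 27.8 |
| dawn | 5.00 | 1.0 | 78.1 |
| dawn | 15.0 | 4.7 | 53.1 |
| dawn | 30.0 | 11.8 | 38.5 |
| dawn | 60.0 | 26.4 | 28.8 |

(each reading ± 0.3 percentage points)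

- the flasks put in order of amount of product, in percent of the substrate charged, best first, at 25 h (violet / green / ochre / grey / red)
- the amount of product, in percent of the substrate charged of the flask you put first, at 25 h
- the amount of product, in percent of the substrate charged of the flask you put last, at 25 h

In every earlier run, substrate and product fall short of the charge. I called the unseen rest the intermediate and took the rate of product as k[second catalyst][reagent][intermediate], with one reagent used per product. The last two readings of dawn and of winter gave:

k = 3.52 M⁻² min⁻¹ at 80 °C

k = 5.97 M⁻² min⁻¹ at 92 °C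

A straight line of ln k against temperature, over this short span, carried that to 100 °C:

k = 8.49 M⁻² min⁻¹

The quantity I carried was the exit constant, k[second catalyst][reagent], a pseudo-first-order constant: the fraction of the intermediate leaving per hour. For green at the start:

exit constant = 0.229 h⁻¹

Two things slowed it. The last readings put intermediate over substrate at 1.56 in dawn and 1.02 in winter, which the same line took to 0.767. So the share of unconverted material standing as intermediate was:

share = 0.434

The reagent was the small correction. Green uses 22.2% of its reagent at full conversion, so I took half of that as the mean loss: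

reagent factor = 0.889

The reagent slowed it less than the share did. Together:

net constant = 0.0885 h⁻¹

Over 25 h that is an exponent of 2.21, so product is 89.1%. I had treated the first step as instantaneous, so I read this figure as high.

The forecast, from the same runs, said “a large unseen pool builds up”. It gave green > red > ochre > grey > violet, with 80% for green (range 68% to 90%) and 4.5% for violet (3% to 6.5%). My figure stood higher than its 80%, but inside its range.

The flasks came out as green > red > ochre > grey > violet, with green at 84.2%.

    substrate + free catalyst ⇌ free catalyst + intermediate (K = 0.870, k = 0.420 M⁻¹ min⁻¹, Ea = 71.0 kJ mol⁻¹, ΔH = −38.0 kJ mol⁻¹)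
    reagent + second catalyst + intermediate → second catalyst + product (k = 7.80 M⁻² min⁻¹, Ea = 45.0 kJ mol⁻¹)
    (constants at 100 °C)

At 25.0 h green still held 9.19% as substrate and 6.65% as intermediate. Scaled to violet's charges, the 0.229 h⁻¹ of green became 0.00507 h⁻¹. With the share 0.434, 25 h and a reagent factor of 97%, the part of its charge that violet still held at the end, it gave 5.20%, and violet stood at 4.69%.

The numbers in the tables were generated by integration with constants of no real substance; noise was put on by code.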